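Lay the two earlier target curves over each other, in fractions of the charge, before asking anything of the new flask.

| flask | starting material | remark | time |
|---|---|---|---|
| winter | 0.34 M | run made earlier |  |
| summer | 1.4 M | run made earlier |  |
| flask | 0.68 M |  | 15 d |

| run | time / d | target / % |
|---|---|---|
| winter | 0.333 | 26 |
| winter | 0.833 | 39 |
| winter | 2.50 | 36 |
| winter | 6.00 | 27 |
| winter | 15.0 | 22 |
| summer | 0.333 | 25 |
| summer | 0.833 | 39 |
| summer | 2.50 | 34 |
| summer | 6.00 | 30 |
| summer | 15.0 | 20 |

(each reading ± 2 percentage points)

- a species is counted by the starting material in it: one self-condensation product counts as two
- the numbers in the tables scatter with a standard deviation of 2 percentage points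
- what may be going on: intermediate A -> side product B; intermediate B -> side product A; starting material -> intermediate A; 2 starting material -> self-condensation product; target <-> isomer of the product; starting material -> target; intermediate A -> intermediate B

* the best time, 15 d at the latest, for target
* the amount of target, in percent of the starting material charged, at that time

The summer charge is 4.12 times the winter charge, yet the widest gap between paired readings is 3 percentage points, against a scatter of 2 points on each reading. We therefore freeze the curve and pool the runs, since the flask's charge of 0.68 M lies between theirs.

The bench rule says the highest reading is the peak, which gives a pooled 0.390 of the charge at 0.833 d. That rule serves for the height but stops at the time: the next reading comes a factor 3.00 later and its pooled value lies only 4 points lower, so the top may stand well after the highest reading. Our own guess for the flask is the geometric mean of those two reading times, 1.44 d.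

We carry one number, the retention, meaning pooled target at 15.0 d divided by pooled target at the peak reading: 0.538.

The forecast gives 38.5 % at 1.2 d, a time earlier than ours, and adds: “Later times only lose target.”

The flask gives 38.9 % at 1.36 d, and the forecast stands.

    intermediate A → side product B (k = 0.00980 h⁻¹)
    intermediate B → side product A (k = 0.0380 h⁻¹)
    starting material → intermediate A (k = 0.0670 h⁻¹)
    2 starting material → self-condensation product (k = 0.00530 M⁻¹ h⁻¹)
    target ⇌ isomer of the product (K = 2.40, k = 0.00270 h⁻¹)
    starting material → target (k = 0.0520 h⁻¹)
    intermediate A → intermediate B (k = 0.170 h⁻¹)

Starting material has a half-life of 0.43 d by its turning into intermediate A alone, while target has 10.7 d by its forward turning into isomer alone. At the peak of the flask target leads its isomer, 38.9 % against 2.66 %, although the equilibrium constant of 2.4 lies on the side of the isomer, which is kinetic control. Retention times the flask's peak of 38.9 % gives 20.9 % at 15.0 d, and the flask holds 20.3 %. In the neighbour flask with 0.17 M of starting material, the peak of 39.8 % gives 21.4 % by retention; the computed amount in that flask at 15.0 d is 20.7 %.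

(Readings and results are simulated with constants of no real substance; noise was put on by code.)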